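Readings and results are simulated for an exercise; scatter was added.

Lay birch beside maple: the target plateau reads lower in maple, 75.4% against 82.7%, yet from the same charge of reagent maple reads more target in moles.

| setting | birch | maple | flask |
|---|---|---|---|
| solid substrate | 0.034 M | 0.075 M | 0.050 M |
| reagent | 0.065 M | 0.065 M | 0.0650 M |
| remark | run made earlier | run made earlier |  |
| time |  |  | 1.0 h |

| run | time / min | target / % |
|---|---|---|
| birch | 6.00 | 73.2 |
| birch | 20.0 | 82.4 |
| birch | 30.0 | 83.2 |
| birch | 50.0 | 81.8 |
| birch | 80.0 | 83.5 |
| maple | 6.00 | 34.0 |
| maple | 20.0 | 75.7 |
| maple | 30.0 | 75.2 |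
| maple | 50.0 | 75.4 |
| maple | 80.0 | 75.3 |

(standard deviation of a reading: 0.5 percentage points)

- target at 1.0 h, in percent of the solid substrate charged
- the change that raises the amount of target at 1.0 h, in percent of the solid substrate charged most ("none" if none brings more than 2 percentage points) (summer / noon / dusk / none)
- amount of target at 1.0 h, in percent of the solid substrate charged, after noon

- summer: doubling the dissolution coefficient of the solid substrate, all else as stated
- noon: doubling the solubility of the solid substrate, all else as stated
- dusk: doubling the amount of reagent, all else as stated

Is the flask still moving at the asked time? Read it as finished: birch and maple stand flat from 20.0 min, and 1.0 h is longer.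

Which charge ends it? Count one reagent per solid substrate consumed, whichever product forms. Maple holds more solid substrate than reagent, so take its 0.065 M of reagent as spent, the limiting reagent; its target of 0.05655 M is then a selectivity of 87.0%. The flask has 0.050 M against 0.0650 M, so solid substrate ends it.

What splits the product? Divide the final [isomer of the product]/[target] by the mean [reagent], halfway between start and end: this selectivity factor is the quantity to carry. Birch gives 0.209 over 0.0480 M, or 4.35 L mol⁻¹. Maple gives 0.149 over 0.03250 M, or 4.60 L mol⁻¹. Take their mean, 4.47 L mol⁻¹.

The flask's mean [reagent] is 0.0400 M, so I reckon 84.8% target. Taken singly, the two runs' factors give yields 0.71 percentage points apart, less than 2 points. Noon and summer, which touch the solid substrate's solubility and dissolution, leave that reckoned mean unchanged. Dusk raises it to 0.105 M, and my reckoned yield falls to 68.0%. My choice is none.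

The forecast agrees, with 85%, 85% after noon and none: “The end yields are set by selectivity, not by time”.

The flask gives 85.4%, 85.4% after noon, best none, and dusk −16 points.

    starting material ⇌ tautomer (K = 0.0286, k = 0.0117 s⁻¹)
    starting material + reagent → isomer of the product (k = 0.0472 L mol⁻¹ s⁻¹)
    reagent + tautomer → target (k = 130 L mol⁻¹ s⁻¹)
    solid substrate ⇌ starting material, rate k4*(cs4 - [starting material]) while solid is left; crystals form when [starting material] > cs4 (solubility = 17.0 mM, k = 0.0105 s⁻¹)

At 0.0599 h in the flask, starting material enters the path to tautomer 5.2 times as fast, forward rate alone, as the path to isomer of the product. The flask ends with 14.6% isomer of the product and 85.4% target, a factor of 4.27 L mol⁻¹ over 0.0400 M. In the neighbour with 0.20 M of solid substrate, reagent ends at 0%, so the carried factor at mean [reagent] 0.03250 M predicts 28.4% target, and that neighbour holds 28.5%.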